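The ratio I start from is how fast the coupling partner is lost to decomposition over how fast it is used in coupling.

- red: substrate 0.064 M; coupling partner 0.0960 M; catalyst 0.64 mM; temperature 108 °C; time 20 d
- amber: substrate 0.064 M; coupling partner 0.0960 M; catalyst 0.64 mM; temperature 100 °C; time 20 d

    substrate + coupling partner + catalyst → catalyst + product (k1 = 0.12 M⁻² s⁻¹, Ea1 = 41.0 kJ mol⁻¹)
    coupling partner → decomposed reagent (k2 = 8.7 × 10⁻⁶ s⁻¹, Ea2 = 117 kJ mol⁻¹)
    (constants at 100 °C)

* which of these there is most of at the end, counted by the substrate in it, red (substrate / product)
* which of these there is most of at the end, counted by the substrate in it, amber (substrate / product)
* final amount of the leader among these, as a percentage of the substrate charged, in red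
* final amount of the leader among these, as a percentage of the substrate charged, in amber

- constants are those at 100 °C; use the activation energies for any other temperature

The catalyst stands on both sides of the coupling step, so I hold it at its charge. The partner's own concentration stands in both rates and cancels from the ratio. That leaves two rates per partner molecule: the decomposition constant, and the coupling constant times catalyst times substrate. I therefore define the break-even concentration as the decomposition constant divided by the coupling constant times the catalyst, which is the substrate concentration at which a partner molecule is as likely to couple as to decompose. Substrate concentration divided by it is the selectivity factor for the partner, coupling against decomposition. In amber it is 0.113 M. In red the ratio at the start is 3.0, and multiplying by the substrate charge gives 0.189 M. This is larger than in amber, and decomposition has the higher activation energy.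

The partner's half-life by decomposition in amber is 0.92 d, much shorter than 20 d, so I expect the partner to be the limiting reagent and count where its charge goes. The share that couples is substrate over substrate plus break-even concentration. In red, a first pass at the substrate charge gives 0.0242 M of product. A second pass at the mean substrate gives 0.0206 M, which leaves 67.8% of the substrate. In amber, the same passes give 0.0347 M, then 0.0280 M, which leaves 56.2%. So I commit to substrate leading in both flasks, with less product in red than in amber.

The forecast names substrate in red at 67.3% and substrate in amber at 55.2%, on these grounds: “The final state is therefore set by the partner running out, not by time.” Its figures differ slightly from mine.

The simulation gives substrate at 67.3% in red and substrate at 55.2% in amber, as the forecast said, with coupling partner at 0% in red and 0% in amber.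

Substrate leads in red because of decomposition: with that step taken away, red ends at 0.123% substrate instead of 67.3%.

Take a neighbour of red charged with 0.024 M of coupling partner. The same break-even concentration gives 0.00606 M, then 0.00584 M of product, or 9.13% of the substrate charged. That neighbour ends with 9.14% product and 90.9% substrate.

The numbers are invented; what happens was integrated by code.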